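The target curve stops short. Over a trace of free catalyst, starting material and partner give target, second substrate and partner give second product, and target may pass reversibly into isomer of the product.

| flask | starting material | second substrate | partner | free catalyst | remark | time |
|---|---|---|---|---|---|---|
| dawn | 0.80 M | 0.25 M | 1.2 M | 0.53 mM | run made earlier |  |
| autumn | 0.80 M | 1.2 M | 1.2 M | 0.53 mM | run made earlier |  |
| larch | 0.80 M | 0.200 M | 1.20 M | 0.53 mM |  | 3.0 d |
| cedar | 0.80 M | 0.400 M | 1.20 M | 0.53 mM |  | 3.0 d |
| alder | 0.80 M | 0.800 M | 1.20 M | 0.53 mM |  | 3.0 d |

| run | time / h | target / % |
|---|---|---|
| dawn | 8.00 | 42 |
| dawn | 15.0 | 61 |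
| dawn | 20.0 | 69 |
| dawn | 30.0 | 76 |
| dawn | 40.0 | 81 |
| dawn | 48.0 | 82 |
| autumn | 2.50 | 8 |
| autumn | 8.00 | 29 |
| autumn | 15.0 | 48 |
| autumn | 20.0 | 57 |
| autumn | 30.0 | 64 |
| autumn | 40.0 | 73 |
| autumn | 48.0 | 76 |

(standard deviation of a reading: 1.5 percentage points)

- on the list of suspects stand: starting material + free catalyst <-> catalyst intermediate A; target <-> isomer of the product; partner + catalyst intermediate B -> free catalyst + second product; second substrate + free catalyst <-> catalyst intermediate B; partner + catalyst intermediate A -> free catalyst + target
- "hardly changes" means that all values lie within two and a half points (for a concentration: within two and a half percent of the largest)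

1. amount of target at the end, in percent of the starting material charged for larch, cedar, alder, in this order
2. how that number moves from the first to the last of them (hardly changes / rises, then falls / falls all the way / falls, then rises / rises all the way)

The ladder of time scales starts with the catalyst, whose charge is hardly any of the starting material charged. Its forms therefore hold a negligible fraction of the material, and target, isomer of the product and unreacted starting material sum to the charge. The next rung is the pseudo-first-order lifetime of starting material, estimated from the target reading at 8.00 h as if all reacted starting material stood as target: 14.7 h in the dawn run and a longer 23.4 h in the autumn run, which holds more second substrate.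

At 48.0 h that lifetime leaves 3.81 % of the starting material in the dawn run, yet target reads 82 %, so the balance books a fraction 14.2 % as isomer of the product. Replace the target curve by its mean, 62.8 % along chords through the readings. The gap divided by that mean and by the time gives 0.00471 h⁻¹, the leak constant: the net fraction of the target present that passes into isomer per hour. The autumn run, with a mean of 52.7 % and 12.8 % of the starting material reckoned left at its last reading, gives 0.00442 h⁻¹ from its own readings. The top rung, 212 h, is longer than either lifetime, so target first rises and then slowly leaks.

Larch nearly repeats the dawn recipe, and alder lies between the dawn and autumn recipes. Holding each curve at its last reading up to 3.0 d, the dawn curve has a mean of 69.2 % and the autumn curve 60.5 %. On these estimates the slower autumn curve leaks less than the dawn curve, 20.5 % against 23.5 %, but keeps more starting material, 4.58 % against 0.743 %. My reckoning therefore puts target at 75.8 % on the dawn curve and 74.9 % on the autumn curve at that time; with larch near the first recipe and alder between the two, it expects a row that hardly changes. The forecast, higher, gave 84.5 %, 84 % and 82.5 %, hardly changes, holding that “the second substrate mainly slows the reaction”.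

The flask gives 73.3 %, 73.5 % and 73.5 %, hardly changes, a little under my reckoning.

    starting material + free catalyst ⇌ catalyst intermediate A (K = 340 L mol⁻¹, k = 2.60 L mol⁻¹ min⁻¹)
    target ⇌ isomer of the product (K = 1.80, k = 9.80 × 10⁻⁵ min⁻¹)
    partner + catalyst intermediate B → free catalyst + second product (k = 1.60 L mol⁻¹ min⁻¹)
    second substrate + free catalyst ⇌ catalyst intermediate B (K = 1.20 L mol⁻¹, k = 2.80 L mol⁻¹ min⁻¹)
    partner + catalyst intermediate A → free catalyst + target (k = 51.0 L mol⁻¹ min⁻¹)

In larch at 0.401 d, the forward half-life of starting material, 0.40 d, stands far below the 4.9 d of target passing into isomer, and target is made 13.0 times faster than it is used up. Over the second half of the time, the leak constant on the mean of the two target values gives 13 percentage points of new isomer in larch, where the flask adds 14 points, and 13 points in alder, where the flask adds 14 points.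

The earlier runs and the new flask were generated by integration with made-up constants, and the scatter is random.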